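**Retrosynthetic overview**
- The target is disconnected at O1–C8a and C4a–C5: rings C and A both come, in one flask, from an open-chain (S)-hydroxy enol-ether triketo ester, ring C closing first and ring A second.
- That open-chain ester is cut at C8–C8a: the γ-carbanion (dianion) of methyl 2-lavandulylacetoacetate opens a chiral 6-aryl-4-methoxy-δ-lactone.
- The δ-lactone (a sacrificial ring that carries C2) comes from a catalytic asymmetric Brassard hetero-Diels–Alder reaction of silyl-protected 4-hydroxy-2-methoxybenzaldehyde.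
- The lavandulyl keto ester comes from methyl acetoacetate and (R)-lavandulyl iodide, made from (R)-lavandulol.
- Ring order: ring B is bought; the δ-lactone is made and opened; ring C, then ring A, close in the last operation.

Assumption: (R)-(−)-lavandulol is bought as the single enantiomer (≥98% ee); C2–C8a and O1 in the explanations are flavanone locants, and the side-chain centre, unchanged throughout, is (S) in the target only because the CIP priorities change.

**Step 1**
Reactants: 1 4-hydroxy-2-methoxybenzaldehyde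
Product: 2 4-(tert-butyldimethylsilyloxy)-2-methoxybenzaldehyde
Conditions: TBSCl, imidazole, DMF, 0 °C → rt
Reagents that add atoms: tert-butyldimethylsilyl chloride, CC(C)(C)[Si](C)(C)Cl
Why: Phenol O-silylation masks the acidic hydroxyl for the Lewis-acid and carbanion steps, and an aryl silyl ether survives both.

**Step 2**
Reactants: 3 methyl (E)-3-methoxybut-2-enoate
Product: 4 (E)-1,3-dimethoxy-1-(trimethylsilyloxy)buta-1,3-diene (Brassard diene)
Conditions: LiN(iPr)2, THF, −78 °C; Me3SiCl, −78 °C → rt; distil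
Reagents that add atoms: chlorotrimethylsilane, C[Si](C)(C)Cl
Why: γ-Deprotonation of the vinylogous ester gives the dienolate, which is O-silylated to the silyl ketene acetal diene.

**Step 3**
Reactants: 2 4-(tert-butyldimethylsilyloxy)-2-methoxybenzaldehyde; 4 Brassard diene
Product: 6 (S)-6-[4-(tert-butyldimethylsilyloxy)-2-methoxyphenyl]-4-methoxy-5,6-dihydro-2H-pyran-2-one, via silyl aldol adduct 5 (not isolated)
Conditions: Ti(OiPr)4/(S)-1,1'-bi-2-naphthol (1:1, 20 mol %), 4 Å MS, toluene, 0 °C → rt; then CF3CO2H (cat.), CH2Cl2, 0 °C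
Reagents that add atoms: none
Why: Catalytic asymmetric Brassard hetero-Diels–Alder reaction (vinylogous Mukaiyama aldol, then lactonisation); the chiral titanium–binaphthol Lewis acid shields one aldehyde face so the diene terminus sets the (S)-carbinol centre (later C2), the ligand antipode being the one that gives the (S)-lactone (sense to be confirmed against known 6-aryl kavalactones).

**Step 4**
Reactants: 7 (R)-lavandulol, (2R)-5-methyl-2-(prop-1-en-2-yl)hex-4-en-1-ol
Product: 8 (R)-lavandulyl iodide, (3R)-3-(iodomethyl)-2,6-dimethylhepta-1,5-diene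
Conditions: I2, PPh3, imidazole, CH2Cl2, 0 °C → rt
Reagents that add atoms: iodine, II
Why: Appel iodination is an SN2 displacement at the primary carbinol carbon, so the adjacent stereocentre and both alkenes are untouched.

**Step 5**
Reactants: 8 (R)-lavandulyl iodide; 9 methyl acetoacetate
Product: 10 methyl (4S)-2-acetyl-7-methyl-4-(prop-1-en-2-yl)oct-6-enoate (methyl 2-lavandulylacetoacetate, C2 epimers)
Conditions: 9 (3 equiv), NaH (2.8 equiv), THF/DMF, 0 °C; then 8, 50 °C
Reagents that add atoms: none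
Why: Acetoacetic ester C-alkylation (SN2) by the soft, weakly basic enolate, used in excess to limit E2 and dialkylation; the lavandulyl centre is not involved and the new α-centre later becomes sp2.

**Step 6**
Reactants: 10 methyl 2-lavandulylacetoacetate; 6 (S)-δ-lactone
Product: 11 methyl (6E,9S)-9-[4-(tert-butyldimethylsilyloxy)-2-methoxyphenyl]-9-hydroxy-7-methoxy-2-[(2S)-5-methyl-2-(prop-1-en-2-yl)hex-4-en-1-yl]-3,5-dioxonon-6-enoate (C2 epimers, enol tautomers)
Conditions: 10 (2.2 equiv), LiN(iPr)2 (4.4 equiv), THF, −78 → 0 °C; then 6, −78 → −20 °C; aq. NH4Cl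
Reagents that add atoms: none
Why: Weiler-dianion Claisen-type acylation: the terminal carbanion of the β-keto ester dianion adds to the lactone carbonyl, which opens by acyl–oxygen cleavage, so the C8–C8a bond forms and the (S)-carbinol C–O bond is never broken.

**Step 7**
Reactants: 11 open-chain (S)-hydroxy enol-ether triketo ester
Product: 14 (2S)-5,7-dihydroxy-2-(4-hydroxy-2-methoxyphenyl)-6-[(2S)-5-methyl-2-(prop-1-en-2-yl)hex-4-en-1-yl]chroman-4-one, via pyranone keto ester 12 (not isolated), via silyl flavanone 13 (not isolated)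
Conditions: (1S)-10-camphorsulfonic acid (0.2 equiv), THF/H2O 20:1, 0 °C → rt; evaporate; 1,8-diazabicyclo[5.4.0]undec-7-ene (DBU, 3 equiv), CH2Cl2, 0 °C → rt; then Et3N·3HF, rt
Reagents that add atoms: water, O
Why: Proposed new method: the acid makes the C9 hydroxyl add to the vinylogous-ester ketone, water is lost and the resulting 4-methoxy-dihydropyrylium-type cation is hydrolysed at the methoxy carbon, so ring C closes as 2,3-dihydro-4H-pyran-4-one 12 with O1 bonded to C8a before ring A exists (this fixes the side chain at C6, not C8) and with the C2–O bond unbroken (S retained); DBU then deprotonates the doubly activated C8 methylene, the vinylogous dienolate attacks the methyl ester through C4a (Dieckmann-type Claisen), loss of methoxide and enolisation aromatise ring A to 13, and fluoride cleaves the aryl silyl ether; the closest known reaction types are the acid-induced Stork–Danheiser-type transposition of 4-methoxy-δ-lactone adducts to dihydropyranones and the biomimetic Claisen cyclisation of 3,5,7-triketo esters to acylphloroglucinols.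

**Compound list**
1 | 4-hydroxy-2-methoxybenzaldehyde | O=Cc1ccc(O)cc1OC | starting material
2 | 4-(tert-butyldimethylsilyloxy)-2-methoxybenzaldehyde | O=Cc1ccc(O[Si](C)(C)C(C)(C)C)cc1OC | intermediate
3 | methyl (E)-3-methoxybut-2-enoate | CO/C(C)=C/C(=O)OC | starting material
4 | (E)-1,3-dimethoxy-1-(trimethylsilyloxy)buta-1,3-diene | C=C(OC)/C=C(/O[Si](C)(C)C)OC | intermediate
5 | methyl (2E,5S)-5-[4-(tert-butyldimethylsilyloxy)-2-methoxyphenyl]-3-methoxy-5-(trimethylsilyloxy)pent-2-enoate | COC(=O)/C=C(/OC)C[C@H](O[Si](C)(C)C)c1ccc(O[Si](C)(C)C(C)(C)C)cc1OC | intermediate (not isolated)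
6 | (S)-6-[4-(tert-butyldimethylsilyloxy)-2-methoxyphenyl]-4-methoxy-5,6-dihydro-2H-pyran-2-one | COC1=CC(=O)O[C@H](c2ccc(O[Si](C)(C)C(C)(C)C)cc2OC)C1 | intermediate
7 | (R)-lavandulol, (2R)-5-methyl-2-(prop-1-en-2-yl)hex-4-en-1-ol | C=C(C)[C@@H](CC=C(C)C)CO | starting material
8 | (3R)-3-(iodomethyl)-2,6-dimethylhepta-1,5-diene | C=C(C)[C@@H](CC=C(C)C)CI | intermediate
9 | methyl acetoacetate | CC(=O)CC(=O)OC | starting material
10 | methyl (4S)-2-acetyl-7-methyl-4-(prop-1-en-2-yl)oct-6-enoate | C=C(C)[C@@H](CC=C(C)C)CC(C(C)=O)C(=O)OC | intermediate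
11 | methyl (6E,9S)-9-[4-(tert-butyldimethylsilyloxy)-2-methoxyphenyl]-9-hydroxy-7-methoxy-2-[(2S)-5-methyl-2-(prop-1-en-2-yl)hex-4-en-1-yl]-3,5-dioxonon-6-enoate | C=C(C)[C@@H](CC=C(C)C)CC(C(=O)OC)C(=O)CC(=O)/C=C(/OC)C[C@H](O)c1ccc(O[Si](C)(C)C(C)(C)C)cc1OC | intermediate
12 | methyl 4-{(2S)-2-[4-(tert-butyldimethylsilyloxy)-2-methoxyphenyl]-4-oxo-3,4-dihydro-2H-pyran-6-yl}-2-[(2S)-5-methyl-2-(prop-1-en-2-yl)hex-4-en-1-yl]-3-oxobutanoate | C=C(C)[C@@H](CC=C(C)C)CC(C(=O)OC)C(=O)CC1=CC(=O)C[C@@H](c2ccc(O[Si](C)(C)C(C)(C)C)cc2OC)O1 | intermediate (not isolated)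
13 | (2S)-2-[4-(tert-butyldimethylsilyloxy)-2-methoxyphenyl]-5,7-dihydroxy-6-[(2S)-5-methyl-2-(prop-1-en-2-yl)hex-4-en-1-yl]chroman-4-one | C=C(C)[C@@H](CC=C(C)C)Cc1c(O)cc2c(c1O)C(=O)C[C@@H](c1ccc(O[Si](C)(C)C(C)(C)C)cc1OC)O2 | intermediate (not isolated)
14 | (2S)-5,7-dihydroxy-2-(4-hydroxy-2-methoxyphenyl)-6-[(2S)-5-methyl-2-(prop-1-en-2-yl)hex-4-en-1-yl]chroman-4-one | C=C(C)[C@@H](CC=C(C)C)Cc1c(O)cc2c(c1O)C(=O)C[C@@H](c1ccc(O)cc1OC)O2 | target

**Totals**
Total steps: 7. Longest linear sequence: 4 steps (1 → 2 → 6 → 11 → 14; the branch 7 → 8 → 10 → 11 → 14 is equally long).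

**Three steps most likely to fail**

Step 7 (double ring closure). Risks: in the acid stage, the enolised C7 ketone could add to the methoxy-bearing carbon and give a γ-pyrone instead of ring C, or the electron-rich benzylic carbinol could ionise. In the base stage, the Claisen closure of ring A could stall, or C2 could erode by retro-oxa-Michael opening. Fallback, setting out from 8 and coming back at 13: ring A is closed thermally through a ketene instead of by base. Compound 8 alkylates tert-butyl acetoacetate (NaH, THF/DMF) to tert-butyl (4S)-2-acetyl-7-methyl-4-(prop-1-en-2-yl)oct-6-enoate F5. Its dianion opens 6 as in step 6 to the tert-butyl ester analogue of 11 F6. Camphorsulfonic acid in wet THF closes ring C, and the pyranone tert-butyl keto ester F7 is isolated. Heating F7 in xylene at 135 °C under a nitrogen sweep expels tert-butanol and gives the acylketene F8. The enol of F8 is a dienylketene that undergoes 6π-electrocyclisation and tautomerises to 13 under neutral conditions. Compound 13 is then desilylated with Et3N·3HF as in step 7.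

Step 6 (dianion opening of the lactone). Risks: the vinylogous-carbonate carbonyl of 6 is a weak electrophile, and the dianion may instead remove the γ-proton of 6 and cause E1cB ring-opening to a dienoate. Fallback, setting out from 6 and coming back at 11: 6 is opened with MeNH(OMe)·HCl/iPrMgCl (THF, −20 °C) to the acyclic Weinreb amide (2E,5S)-5-[4-(tert-butyldimethylsilyloxy)-2-methoxyphenyl]-5-hydroxy-N,3-dimethoxy-N-methylpent-2-enamide F4. Its hydroxyl is first converted to the lithium alkoxide with LiN(SiMe3)2, so no ring-opening elimination is possible. The dianion of 10 is then acylated by F4 through the chelated tetrahedral intermediate, and aqueous NH4Cl gives 11.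

Step 3 (asymmetric hetero-Diels–Alder). Risks: the 2,4-dioxygenated aldehyde is deactivated, so conversion or ee may be low. Fallback, setting out from 2 and coming back at 6: bought 2,2,6-trimethyl-4H-1,3-dioxin-4-one is converted (LiN(iPr)2, Me3SiCl) into the silyl dienol ether 2,2-dimethyl-4-methylene-6-(trimethylsilyloxy)-4H-1,3-dioxine F1. A catalytic asymmetric vinylogous Mukaiyama aldol addition of F1 to 2 (Cu(OTf)2/(R)-2,2'-bis(di-p-tolylphosphino)-1,1'-binaphthyl/tetrabutylammonium difluorotriphenylsilicate, THF, −78 °C, acidic work-up; ligand antipode chosen for the (S)-carbinol) gives the hydroxy dioxinone 6-{(2S)-2-[4-(tert-butyldimethylsilyloxy)-2-methoxyphenyl]-2-hydroxyethyl}-2,2-dimethyl-4H-1,3-dioxin-4-one F2. Heating F2 in toluene at 110 °C (retro-[4+2] to the acylketene, trapped by the δ-hydroxyl) gives the lactone dione (S)-6-[4-(tert-butyldimethylsilyloxy)-2-methoxyphenyl]dihydro-2H-pyran-2,4(3H)-dione F3. O-Methylation of F3 (Me2SO4, K2CO3, acetone) gives 6.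

**Further compounds**
F1 | step 3 | 2,2-dimethyl-4-methylene-6-(trimethylsilyloxy)-4H-1,3-dioxine | C=C1C=C(O[Si](C)(C)C)OC(C)(C)O1
F2 | step 3 | 6-{(2S)-2-[4-(tert-butyldimethylsilyloxy)-2-methoxyphenyl]-2-hydroxyethyl}-2,2-dimethyl-4H-1,3-dioxin-4-one | CC1(C)OC(=O)C=C(C[C@H](O)c2ccc(O[Si](C)(C)C(C)(C)C)cc2OC)O1
F3 | step 3 | (S)-6-[4-(tert-butyldimethylsilyloxy)-2-methoxyphenyl]dihydro-2H-pyran-2,4(3H)-dione | O=C1CC(=O)O[C@H](c2ccc(O[Si](C)(C)C(C)(C)C)cc2OC)C1
F4 | step 6 | (2E,5S)-5-[4-(tert-butyldimethylsilyloxy)-2-methoxyphenyl]-5-hydroxy-N,3-dimethoxy-N-methylpent-2-enamide | CON(C)C(=O)/C=C(/OC)C[C@H](O)c1ccc(O[Si](C)(C)C(C)(C)C)cc1OC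
F5 | step 7 | tert-butyl (4S)-2-acetyl-7-methyl-4-(prop-1-en-2-yl)oct-6-enoate | C=C(C)[C@@H](CC=C(C)C)CC(C(C)=O)C(=O)OC(C)(C)C
F6 | step 7 | tert-butyl (6E,9S)-9-[4-(tert-butyldimethylsilyloxy)-2-methoxyphenyl]-9-hydroxy-7-methoxy-2-[(2S)-5-methyl-2-(prop-1-en-2-yl)hex-4-en-1-yl]-3,5-dioxonon-6-enoate | C=C(C)[C@@H](CC=C(C)C)CC(C(=O)OC(C)(C)C)C(=O)CC(=O)/C=C(/OC)C[C@H](O)c1ccc(O[Si](C)(C)C(C)(C)C)cc1OC
F7 | step 7 | tert-butyl 4-{(2S)-2-[4-(tert-butyldimethylsilyloxy)-2-methoxyphenyl]-4-oxo-3,4-dihydro-2H-pyran-6-yl}-2-[(2S)-5-methyl-2-(prop-1-en-2-yl)hex-4-en-1-yl]-3-oxobutanoate | C=C(C)[C@@H](CC=C(C)C)CC(C(=O)OC(C)(C)C)C(=O)CC1=CC(=O)C[C@@H](c2ccc(O[Si](C)(C)C(C)(C)C)cc2OC)O1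
F8 | step 7 | 4-{(2S)-2-[4-(tert-butyldimethylsilyloxy)-2-methoxyphenyl]-4-oxo-3,4-dihydro-2H-pyran-6-yl}-2-[(2S)-5-methyl-2-(prop-1-en-2-yl)hex-4-en-1-yl]-3-oxobut-1-en-1-one (acylketene) | C=C(C)[C@@H](CC=C(C)C)CC(=C=O)C(=O)CC1=CC(=O)C[C@@H](c2ccc(O[Si](C)(C)C(C)(C)C)cc2OC)O1
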